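The dihydrofuran ring (O1, C2, C3, C3a, C7a) with the exocyclic carbon C9 on C3 is treated as the pyranone ring of a flavanone from which the carbonyl carbon has been squeezed out. The whole plan therefore rests on making the C3–C3a bond by a 1,2-shift of the benzo ring. One iodine(III) oxidation in trimethyl orthoformate shrinks the six-membered ring to five, turns C9 into a methyl ester and sets C3 trans to the C2 aryl group. The precursor is a (2R)-flavanone with veratryl at C2, a bromide at C6 as the handle for the acrylate, and a mesylate masking the C8 phenol. Its one stereocentre is set by catalytic asymmetric conjugate addition.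

Key step: step 5

Assumption: the (S)-configured t-BuPyOX ligand is taken to deliver the aryl group to the chromone face that gives the (2R)-flavanone, as mapped from its sense on cyclic enones. If the first run shows the opposite sense, the (R)-ligand is used and nothing else changes.

Step 1
Reactants: 1 2',3'-dihydroxyacetophenone
Product: 2 3-acetyl-2-hydroxyphenyl methanesulfonate (2'-hydroxy-3'-mesyloxyacetophenone)
Conditions: MsCl (1.0 equiv), Et3N (1.1 equiv), CH2Cl2, −20 → 0 °C
Reagents that add atoms: methanesulfonyl chloride, CS(=O)(=O)Cl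
Why: Chemoselective O-sulfonylation, in which the 2'-OH is tied up in a six-membered hydrogen bond to the ketone and flanked on both sides, so one equivalent of electrophile should be taken by the free, less hindered 3'-OH, and a sulfonate, unlike an acyl group, does not wander to the neighbouring oxygen later.

Step 2
Reactants: 2 3-acetyl-2-hydroxyphenyl methanesulfonate
Product: 3 3-acetyl-5-bromo-2-hydroxyphenyl methanesulfonate (5'-bromo-2'-hydroxy-3'-mesyloxyacetophenone)
Conditions: Br2 (1.05 equiv), NaOAc (1.2 equiv), AcOH, rt
Reagents that add atoms: bromine, BrBr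
Why: Electrophilic aromatic bromination, where the 2'-OH is the only strong donor left and both its ortho positions are blocked, so bromine should enter para to it at C5' (also meta to the acetyl group), no free catechol is exposed to the oxidant, and the acetate buffer holds back acid-catalysed enolisation and thus side-chain bromination.

Step 3
Reactants: 3 3-acetyl-5-bromo-2-hydroxyphenyl methanesulfonate
Product: 5 6-bromo-4-oxo-4H-chromen-8-yl methanesulfonate, via enaminone 4 (not isolated)
Conditions: Me2NCH(OMe)2 (2 equiv), PhMe, 90 °C; evaporate; conc. HCl, CH2Cl2, 40 °C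
Reagents that add atoms: N,N-dimethylformamide dimethyl acetal, COC(OC)N(C)C
Why: Enaminone condensation of the methyl ketone with the amide acetal, followed by acid-induced 6-endo-trig addition of the phenol oxygen to the β-carbon and loss of dimethylamine, is the standard chromone synthesis, and it needs no strong base, so the sulfonate should survive.

Step 4
Reactants: 5 6-bromo-4-oxo-4H-chromen-8-yl methanesulfonate; 6 3,4-dimethoxyphenylboronic acid (2 equiv)
Product: 7 (2R)-6-bromo-2-(3,4-dimethoxyphenyl)-4-oxochroman-8-yl methanesulfonate, i.e. (R)-6-bromo-2-(3,4-dimethoxyphenyl)-8-(methanesulfonyloxy)chroman-4-one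
Conditions: Pd(OCOCF3)2 (5 mol %), (S)-t-BuPyOX (6 mol %), NH4PF6 (30 mol %), H2O (5 equiv), ClCH2CH2Cl, 60 °C, air
Reagents that add atoms: none
Why: Palladium(II)-catalysed asymmetric conjugate addition of an arylboronic acid to a chromone (transmetalation, face-selective carbopalladation of C2=C3, protonolysis), in which the tert-butyl group of the ligand shields one face and sets C2 as R, the cycle stays at Pd(II) so the C–Br bond is left alone, and the base-free medium should not open a flavanone that carries a good aryloxide leaving group.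

Step 5
Reactants: 7 (2R)-6-bromo-2-(3,4-dimethoxyphenyl)-4-oxochroman-8-yl methanesulfonate
Product: 11 methyl (2R,3R)-5-bromo-2-(3,4-dimethoxyphenyl)-7-(methanesulfonyloxy)-2,3-dihydrobenzofuran-3-carboxylate (2,3-trans), via enol ether 8 (not isolated), via iodane ketal 9 (not isolated), via dimethoxycarbenium ion 10 (not isolated)
Conditions: HC(OMe)3 (solvent), conc. H2SO4 (cat.), 0 °C; then PhI(OAc)2 (1.2 equiv), 0 °C → rt
Reagents that add atoms: trimethyl orthoformate, COC(OC)OC
Why: Acid and orthoformate convert ketone 7 into enol ether 8, whose C3 attacks the iodine(III) centre from the face opposite to the C2 veratryl group, and methanol caps C4 to give the 2,3-trans iodane ketal 9. In the half-chair of 9 that keeps both the aryl group and the iodane equatorial, the C4–C4a bond stands antiperiplanar to C3–I, so C4a moves from C4 to C3 while iodobenzene leaves, driven by the two ketal oxygens, and cation 10 then hands a methyl group to acetate to leave ester 11. The closest known reaction type is this very one, the iodine(III) or thallium(III) oxidative ring contraction of flavanones in trimethyl orthoformate, a semipinacol-like 1,2-aryl shift. The dihydrofuran ring is closed by contraction and not by end-to-end cyclisation: C4a displaces the iodane at C3 in a formally 3-exo-tet, phenonium-type bridging and the old C4–C4a bond opens. C3 is set by substrate control, since anti attack dictated by C2 followed by inversion in the shift places the ester trans to the aryl group (2R,3R), while no bond at C2 is touched. The step needs the benzo-ring shift to win over veratryl shift, dehydrogenation and pyranone opening; the ketal gives its push only to the C4a shift, a veratryl shift would need the diaxial conformer and the lone pair of O1, which the para bromide and the ortho mesylate drain, and both groups are merely meta to the migrating C4a.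

Step 6
Reactants: 11 methyl (2R,3R)-5-bromo-2-(3,4-dimethoxyphenyl)-7-(methanesulfonyloxy)-2,3-dihydrobenzofuran-3-carboxylate
Product: 12 (2R,3S)-5-bromo-2-(3,4-dimethoxyphenyl)-3-(hydroxymethyl)-2,3-dihydrobenzofuran-7-yl methanesulfonate
Conditions: LiBH4 (1.5 equiv), THF, 0 °C → rt; aq NH4Cl
Reagents that add atoms: none
Why: Chemoselective ester reduction with lithium borohydride, which leaves aryl sulfonate and aryl bromide alone, is cold and weakly basic enough to avoid deprotonation at C3 (which would expel O1 by β-elimination), and removes the carbonyl group so that C3 is safe in the hot basic steps that follow; the change of the C3 descriptor from R to S is a matter of CIP ranking only.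

Step 7
Reactants: 12 (2R,3S)-5-bromo-2-(3,4-dimethoxyphenyl)-3-(hydroxymethyl)-2,3-dihydrobenzofuran-7-yl methanesulfonate; 13 methyl acrylate (2 equiv)
Product: 14 methyl (E)-3-[(2R,3S)-2-(3,4-dimethoxyphenyl)-3-(hydroxymethyl)-7-(methanesulfonyloxy)-2,3-dihydrobenzofuran-5-yl]acrylate
Conditions: Pd(OAc)2 (5 mol %), P(o-tol)3 (10 mol %), Et3N (2 equiv), DMF, 100 °C
Reagents that add atoms: none
Why: Mizoroki–Heck reaction, in which oxidative addition takes place only at the unhindered C5–Br bond because aryl mesylates need special electron-rich ligands, syn insertion and syn β-hydride elimination give the E-cinnamate, and the free primary alcohol is a spectator.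

Step 8
Reactants: 14 methyl (E)-3-[(2R,3S)-2-(3,4-dimethoxyphenyl)-3-(hydroxymethyl)-7-(methanesulfonyloxy)-2,3-dihydrobenzofuran-5-yl]acrylate
Product: 16 (E)-3-[(2R,3S)-2-(3,4-dimethoxyphenyl)-7-hydroxy-3-(hydroxymethyl)-2,3-dihydrobenzofuran-5-yl]acrylic acid (target), via mesyloxy acid 15 (not isolated)
Conditions: 2 M aq NaOH (6 equiv), MeOH–THF, 60 °C, Ar; then 1 M HCl, 0 °C
Reagents that add atoms: sodium hydroxide, [Na+].[OH-] (its oxygen becomes the carboxyl OH)
Why: Saponification of the cinnamate and hydroxide cleavage of the aryl sulfonate at sulfur (elimination to sulfene, E1cB) run in one flask, neither C2 nor C3 carries a carbonyl-activated hydrogen any more so both centres should hold, and cold acidification frees the acid and the phenol.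

Compound list
1 | 2',3'-dihydroxyacetophenone | CC(=O)c1cccc(O)c1O | starting material
2 | 3-acetyl-2-hydroxyphenyl methanesulfonate | CC(=O)c1cccc(OS(C)(=O)=O)c1O | intermediate
3 | 3-acetyl-5-bromo-2-hydroxyphenyl methanesulfonate | CC(=O)c1cc(Br)cc(OS(C)(=O)=O)c1O | intermediate
4 | 5-bromo-3-[(E)-3-(dimethylamino)prop-2-enoyl]-2-hydroxyphenyl methanesulfonate (enaminone, not isolated) | CN(C)/C=C/C(=O)c1cc(Br)cc(OS(C)(=O)=O)c1O | intermediate
5 | 6-bromo-4-oxo-4H-chromen-8-yl methanesulfonate | O=c1ccoc2c(OS(C)(=O)=O)cc(Br)cc12 | intermediate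
6 | 3,4-dimethoxyphenylboronic acid | COc1ccc(B(O)O)cc1OC | starting material
7 | (2R)-6-bromo-2-(3,4-dimethoxyphenyl)-4-oxochroman-8-yl methanesulfonate | COc1ccc([C@@H]2Oc3c(OS(C)(=O)=O)cc(Br)cc3C(=O)C2)cc1OC | intermediate
8 | (2R)-6-bromo-2-(3,4-dimethoxyphenyl)-4-methoxy-2H-chromen-8-yl methanesulfonate (enol ether, not isolated) | COc1ccc([C@@H]2Oc3c(OS(C)(=O)=O)cc(Br)cc3C(OC)=C2)cc1OC | intermediate
9 | (2S,3S)-3-[acetoxy(phenyl)-λ3-iodanyl]-6-bromo-2-(3,4-dimethoxyphenyl)-4,4-dimethoxychroman-8-yl methanesulfonate (2,3-trans; C2 has the same spatial arrangement as in 7, the descriptor changes by CIP ranking; not isolated) | COc1ccc([C@@H]2Oc3c(OS(C)(=O)=O)cc(Br)cc3C(OC)(OC)[C@H]2I(OC(C)=O)c2ccccc2)cc1OC | intermediate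
10 | [(2R,3R)-5-bromo-2-(3,4-dimethoxyphenyl)-7-(methanesulfonyloxy)-2,3-dihydrobenzofuran-3-yl]dimethoxymethylium (not isolated) | COc1ccc([C@@H]2Oc3c(OS(C)(=O)=O)cc(Br)cc3[C@H]2C(OC)=[O+]C)cc1OC | intermediate
11 | methyl (2R,3R)-5-bromo-2-(3,4-dimethoxyphenyl)-7-(methanesulfonyloxy)-2,3-dihydrobenzofuran-3-carboxylate (trans) | COc1ccc([C@@H]2Oc3c(OS(C)(=O)=O)cc(Br)cc3[C@H]2C(=O)OC)cc1OC | intermediate
12 | (2R,3S)-5-bromo-2-(3,4-dimethoxyphenyl)-3-(hydroxymethyl)-2,3-dihydrobenzofuran-7-yl methanesulfonate | COc1ccc([C@@H]2Oc3c(OS(C)(=O)=O)cc(Br)cc3[C@H]2CO)cc1OC | intermediate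
13 | methyl acrylate | C=CC(=O)OC | starting material
14 | methyl (E)-3-[(2R,3S)-2-(3,4-dimethoxyphenyl)-3-(hydroxymethyl)-7-(methanesulfonyloxy)-2,3-dihydrobenzofuran-5-yl]acrylate | COc1ccc([C@@H]2Oc3c(OS(C)(=O)=O)cc(/C=C/C(=O)OC)cc3[C@H]2CO)cc1OC | intermediate
15 | (E)-3-[(2R,3S)-2-(3,4-dimethoxyphenyl)-3-(hydroxymethyl)-7-(methanesulfonyloxy)-2,3-dihydrobenzofuran-5-yl]acrylic acid (present as its sodium salt, not isolated) | COc1ccc([C@@H]2Oc3c(OS(C)(=O)=O)cc(/C=C/C(=O)O)cc3[C@H]2CO)cc1OC | intermediate
16 | (E)-3-[(2R,3S)-2-(3,4-dimethoxyphenyl)-7-hydroxy-3-(hydroxymethyl)-2,3-dihydrobenzofuran-5-yl]acrylic acid | COc1ccc([C@@H]2Oc3c(O)cc(/C=C/C(=O)O)cc3[C@H]2CO)cc1OC | target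

Total step count: 8. Longest linear sequence: 8 (from 1).

Steps most likely to fail

Step 5 (key step). The benzo-ring shift may lose out to migration of the veratryl group, to loss of the iodane together with the C2 hydrogen (dehydrogenation), or to attack of iodine(III) on the electron-rich veratryl ring. Acid-induced opening of the pyranone before the oxidation may also erode the enantiomeric purity. The fallback runs from 7 back to 11 and separates halogenation, ketal formation and shift, so that no oxidant is present when the bond migrates.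
- α-Bromination of 7 with CuBr2 in EtOAc–CHCl3 at reflux should give the 2,3-trans bromoketone (2S,3S)-3,6-dibromo-2-(3,4-dimethoxyphenyl)-4-oxochroman-8-yl methanesulfonate F1.
- HC(OMe)3, MeOH and catalytic TsOH should convert it into the ketal (2S,3S)-3,6-dibromo-2-(3,4-dimethoxyphenyl)-4,4-dimethoxychroman-8-yl methanesulfonate F2.
- AgBF4 in MeOH–HC(OMe)3 then pulls off the equatorial bromide and C4a shifts to C3 with inversion. This is the silver-assisted 1,2-aryl migration of α-bromo aryl ketals to arylacetic esters, and it gives 11 after aqueous work-up.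

Step 4. Facial selectivity may be poor on this 8-substituted chromone. The electron-rich boronic acid may be lost by protodeboronation or homocoupling before it transfers its aryl group. Any palladium(0) that forms may start cross-coupling at the bromide. The fallback runs from 3 back to 7, builds the racemate by chalcone chemistry and resolves it catalytically.
- BF3·OEt2-mediated aldol condensation of 3 with 3,4-dimethoxybenzaldehyde in dioxane (an acidic Claisen–Schmidt variant, chosen to spare the sulfonate) should give the chalcone 5-bromo-3-[(E)-3-(3,4-dimethoxyphenyl)prop-2-enoyl]-2-hydroxyphenyl methanesulfonate F3.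
- Oxa-Michael ring closure with NaOAc in refluxing EtOH gives racemic 6-bromo-2-(3,4-dimethoxyphenyl)-4-oxochroman-8-yl methanesulfonate F4.
- Kinetic resolution by asymmetric transfer hydrogenation (Cp*RhCl(TsDPEN), HCO2H–Et3N, EtOAc) uses the catalyst antipode that reduces the (S)-ketone faster. It turns that enantiomer into the cis alcohol (2S,4S)-6-bromo-2-(3,4-dimethoxyphenyl)-4-hydroxychroman-8-yl methanesulfonate F5 and leaves 7, which is separated by chromatography.

Step 1. Sulfonylation may go to the wrong oxygen or to both oxygens. The fallback runs from 1 back to 5 and lets the ring closure use up O2' first, so that only one hydroxyl group is left for the sulfonyl chloride.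
- Bromination of 1 (Br2, NaOAc, AcOH) should take place at C5', the only position that is para to a hydroxyl group and neither ortho nor para to the acetyl group. It gives 5'-bromo-2',3'-dihydroxyacetophenone F6.
- DMF dimethyl acetal and then HCl lead through the enaminone (E)-1-(5-bromo-2,3-dihydroxyphenyl)-3-(dimethylamino)prop-2-en-1-one F7 to 6-bromo-8-hydroxy-4H-chromen-4-one F8.
- MsCl and Et3N then meet a single phenol and give 5.

Further compounds
F1 | step 5 | (2S,3S)-3,6-dibromo-2-(3,4-dimethoxyphenyl)-4-oxochroman-8-yl methanesulfonate (2,3-trans) | COc1ccc([C@@H]2Oc3c(OS(C)(=O)=O)cc(Br)cc3C(=O)[C@H]2Br)cc1OC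
F2 | step 5 | (2S,3S)-3,6-dibromo-2-(3,4-dimethoxyphenyl)-4,4-dimethoxychroman-8-yl methanesulfonate (2,3-trans) | COc1ccc([C@@H]2Oc3c(OS(C)(=O)=O)cc(Br)cc3C(OC)(OC)[C@H]2Br)cc1OC
F3 | step 4 | 5-bromo-3-[(E)-3-(3,4-dimethoxyphenyl)prop-2-enoyl]-2-hydroxyphenyl methanesulfonate | COc1ccc(/C=C/C(=O)c2cc(Br)cc(OS(C)(=O)=O)c2O)cc1OC
F4 | step 4 | racemic 6-bromo-2-(3,4-dimethoxyphenyl)-4-oxochroman-8-yl methanesulfonate | COc1ccc(C2Oc3c(OS(C)(=O)=O)cc(Br)cc3C(=O)C2)cc1OC
F5 | step 4 | (2S,4S)-6-bromo-2-(3,4-dimethoxyphenyl)-4-hydroxychroman-8-yl methanesulfonate (2,4-cis) | COc1ccc([C@H]2Oc3c(OS(C)(=O)=O)cc(Br)cc3[C@@H](O)C2)cc1OC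
F6 | step 1 | 5'-bromo-2',3'-dihydroxyacetophenone | CC(=O)c1cc(Br)cc(O)c1O
F7 | step 1 | (E)-1-(5-bromo-2,3-dihydroxyphenyl)-3-(dimethylamino)prop-2-en-1-one | CN(C)/C=C/C(=O)c1cc(Br)cc(O)c1O
F8 | step 1 | 6-bromo-8-hydroxy-4H-chromen-4-one | O=c1ccoc2c(O)cc(Br)cc12
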